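You cannot read north's progress off its crystals: the red run showed solid at 0% after 8.00 min with target at 77.8%, so the rest stood dissolved and unreacted.

all flasks: solid electrophile 0.078 M

| charge | nucleophile | remark | time |
|---|---|---|---|
| red | 0.13 M | run made earlier |  |
| teal | 0.42 M | run made earlier |  |
| north | 0.0940 M |  | 15 min |
| north-east | 0.190 M |  | 15 min |
| south | 0.370 M |  | 15 min |

| run | time / min | solid electrophile / % | target / % |
|---|---|---|---|
| red | 2.00 | 56.7 | 17.0 |
| red | 4.00 | 29.8 | 38.8 |
| red | 6.00 | 4.6 | 61.3 |
| red | 8.00 | 0 | 77.8 |
| red | 10.0 | 0 | 84.6 |
| red | 12.0 | 0.2 | 90.0 |
| red | 15.0 | 0.1 | 95.9 |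
| teal | 2.00 | 50.5 | 36.5 |
| teal | 4.00 | 5.0 | 78.6 |
| teal | 6.00 | 0 | 99.3 |
| teal | 8.00 | 0.6 | 99.7 |
| teal | 10.0 | 1.0 | 100.0 |
| teal | 12.0 | 0 | 100.6 |
| teal | 15.0 | 0 | 98.7 |

(scatter of a reading: 1 percentage point)

- part of the solid electrophile that has reacted (what has only dissolved counts as not reacted) at the end, north
- part of the solid electrophile that has reacted (what has only dissolved counts as not reacted) at the end, north-east
- part of the solid electrophile that has reacted (what has only dissolved counts as not reacted) at the end, south
- what raising the concentration of nucleophile from its lowest to its highest value here does to the part of the solid electrophile that has reacted (what has only dissolved counts as not reacted) (changes below 5 percentage points count as none) (no change / it falls / it rises)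

- at the start none of the solid electrophile is in solution
- what has only dissolved of solid electrophile counts as not reacted

Expect the crystals to vanish before you come, as red's solid read 0% at 8.00 min, but leave the flasks stirring to 15 min: red's target was still climbing to 95.9%. Call u the unreacted fraction of the charge and x the nucleophile charged in excess, as a fraction of that charge. I take the tail as second order (solid electrophile is the limiting reagent), so ln((x+u)/u) climbs straight, with slope x times the tail rate, the second-order constant times the charge. Red, with x at 66.7%, gives 0.313 /min, a reading with the scatter of 1 percentage point.

North has x at 20.5%. Scaling red's target at 6.00 min by the nucleophile charge, I start from u at 55.7%, where the logarithm is 0.314. It gains 0.578 by 15 min, leaving u at 14.3%, so I commit to 85.7% reacted. North-east, with x at 144% and u from 10.4%, gives 99.8%. South, charged below teal, should finish as teal did, near 100.0%.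

The forecast says 85%, 99% and 100%, and of the trend, it rises: “Integrating the second-order tail to 15 min leaves about 15% unreacted”. For north it stands 0.70 points below my figure.

The flasks give 85.5%, 99.6% and >99.9%; of the reacted part, from the lowest nucleophile to the highest, it rises, by 15 points.

    electrophile + nucleophile → acid set free + target (k = 0.0690 /M/s)
    nucleophile + acid set free ⇌ protonated nucleophile, settled at all times (K = 220 /M)
    solid electrophile ⇌ electrophile, rate k3*(cs3 - [electrophile]) while solid is left; crystals form when [electrophile] > cs3 (solubility = 42.0 mM, k = 0.00970 /s)
    acid set free → by-product carried off (k = 0.220 /s)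
    electrophile + acid set free ⇌ idle adduct, settled at all times (K = 17.0 /M)

In north the half-life of electrophile by its reaction with nucleophile lengthens from 2.3 min at 2.61 min to 6.3 min at 15.0 min, while at that time acid set free has a half-life of 0.053 min by its turning into by-product carried off. The tail rate, with nucleophile at 28.4% of its own charge, gives 6.46 min for that electrophile half-life. In north-east, starting from electrophile at 11.3% after 7.50 min, the same climb gives 0.357% at 15.0 min, where the flask holds 0.390%.

(The numbers in the tables are calculated on assumed constants.)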